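A flat yield is easily mistaken for the rate at which a product was born, and this flask turns on that pitfall.

in all of them: substrate 0.20 mM
- teal: first nucleophile 0.80 equiv; second nucleophile 0.65 equiv; run made earlier
- amber: first nucleophile 0.80 equiv; second nucleophile 0.98 equiv; run made earlier
- flask: first nucleophile 0.800 equiv; second nucleophile 1.30 equiv; time 4.0 min

| run | time / min | other capture product / % | target / % | substrate / % |
|---|---|---|---|---|
| teal | 0.667 | 34.7 | 18.8 | 0.6 |
| teal | 1.50 | 35.1 | 19.7 | 0 |
| teal | 3.00 | 33.6 | 19.7 | 0 |
| teal | 5.00 | 34.9 | 19.8 | 0 |
| amber | 0.417 | 40.0 | 17.6 | 5.4 |
| amber | 0.833 | 42.3 | 17.4 | 0 |
| amber | 2.00 | 43.4 | 16.7 | 0 |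
| amber | 5.00 | 43.3 | 18.3 | 0.5 |

(standard deviation of a reading: 0.5 percentage points)

- share of other capture product in other capture product plus target at 0.30 s
- share of other capture product in other capture product plus target at 8.0 s
- share of other capture product in other capture product plus target at 4.0 min
- which of other capture product and target there is more of at 4.0 min



In the teal and amber runs, other capture product and target stay level through the later readings, yet at 5.00 min they sum to 54.7 % in teal and 61.6 % in amber. Both sides of this dispute charge the substrate that did not become other capture product to the first nucleophile, so at that time the logarithm of the fraction of first nucleophile left over the logarithm of the fraction of second nucleophile left reads 2.18 in teal and 2.12 in amber. I carry their mean, 2.15, as the capture ratio σ, the selectivity factor of first over second nucleophile.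

The forecast takes target as a steady 30 % of the substrate the first nucleophile consumes, in both runs, and finds that “simple parallel second-order capture fits well”. For the flask it gives 71.5 % at 0.30 s, 74.7 % at 8.0 s and 76 % at 4.0 min, with other capture product ahead.

I hold instead that the first nucleophile makes target and nothing else, and that the unseen part leaves target afterwards, before the earliest reading at 0.417 min. The flask's start share is then c(second nucleophile)/(c(second nucleophile) + σ c(first nucleophile)), which is 43.1 %. Putting this answer back with midway nucleophile levels gives the flask an end yield of other capture product of 49.5 %, and a second round gives 47.2 %. That brackets the forecast's 49 %, so on this end yield we stand together, and we part at the start.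

The flask gives 43.6 % at 0.30 s, 67.0 % at 8.0 s and 75.7 % at 4.0 min, with 48.6 % of other capture product against 15.6 % of target. My start share is about level with the first of these. The forecast's number stands beside the flask's at 4.0 min, 76 % against 75.7 %, a time long against both the relaxation half-life of target and isomer of the product, 1.24 s, and the half-life of the substrate's passing into intermediate, 0.096 min.

    second nucleophile + intermediate → other capture product (k = 10000 M⁻¹ s⁻¹)
    first nucleophile + intermediate → target (k = 22000 M⁻¹ s⁻¹)
    target ⇌ isomer of the product (K = 2.30, k = 0.390 s⁻¹)
    substrate → intermediate (k = 0.120 s⁻¹)

The neighbouring flask charges 0.330 equiv of second nucleophile, with the rest as in the flask. The capture ratio gives it a start share of 16.1 %, and it shows 16.4 % at 0.30 s. The neighbouring flask's share climbs to 35.8 % at 8.0 s and 51.4 % at 4.0 min, where other capture product stands at 24.3 % and the isomer of the product holds the most, 52.8 %.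

The earlier runs and the new flask are simulated on assumed constants; noise was put on by code.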